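(The constants are assumed, and the outcome is calculated.)

In a closed, stirred vessel of constant volume you charge solid X and a dose of L; X enters solution as D, D couples with L to give D.L, and L also pairs off to L2.

    2 L → L2 (k1 = 0.0051 /M/min)
    X ⇌ D, rate k2*(cs2 - [D]) while solid is left; crystals form when [D] > cs2 (cs2 = 0.70 M, k2 = 0.0039 /min)
    D + L → D.L (k3 = 0.0093 /M/min)

| flask | X | L | time |
|---|---|---|---|
| midnight | 0.020 M | 0.900 equiv | 2.5 h |
| noon | 0.060 M | 0.900 equiv | 2.5 h |
| summer | 0.15 M | 0.900 equiv | 2.5 h |
| dawn | 0.50 M | 0.900 equiv | 2.5 h |
| dusk | 1.5 M | 0.900 equiv | 2.5 h |

- amount of D.L at the end, in percent of the X charged for midnight, noon, summer, dawn, dusk, in this order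
- how the row runs (falls, then rises / rises, then falls / hardly changes / falls all the way / rises all the way)

- where a step has two of a species, its rate is k times that concentration squared, and two are used at each turn
- given per volume of solution although it is solid: X
- at the start none of X is in solution
- "hardly changes" means that all values lie within two and a half points (for a concentration: within two and a half percent of the largest)
- run time (midnight): 2.5 h

Two numbers seem not to go together: the dissolving coefficient 0.0039 /min suggests a half-life of 178 min, yet midnight's solid should clear in minutes. They fit because the coefficient multiplies a gap, the solubility minus c(D), and not the amount of solid, and in midnight c(D) cannot pass the 0.020 M charged, so the gap stays close to the solubility. Freeze the gap there and X goes at the fixed rate 0.00273 M/min, the same for each charge; call this the dissolving ceiling, an upper bound, since any c(D) narrows the gap. Dividing a charge by the ceiling gives its clearing time, which for midnight is 7.33 min, far shorter than that half-life. For dawn it is 183 min and for dusk 549 min, and both are longer than the run, so I expect solid left in these two flasks and at most 0.409 M dissolved in each. My reckoning stops there, short of D.L.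

The forecast goes on to D.L with 2.4 %, 6.2 %, 11.8 %, 12.1 % and 7.1 %, a row that rises, then falls; for dusk it says “Dimerisation consumes L quickly and dissolution limits D”.

The simulation gives 2.35 %, 6.23 %, 11.8 %, 12.1 % and 7.07 %, a row that rises, then falls, and the forecast holds within its margin.

In midnight, half of the dissolving is done by 0.0618 h, against 0.0611 h from the ceiling, while half of the coupling is done by 1.26 h, far later, and at the end the solid stands at 0 % and D, the resting state, at 97.6 %, with a half-life by coupling of 73 h, far longer than the run. In dusk the solid still stands at 77.8 % at the end, and the 0.333 M dissolved is below the 0.409 M of the ceiling and close to dawn's 0.322 M.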